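(The numbers of this flask are made up; what happens was integrated by code.)

The vessel holds two liquid phases: substrate in the first meets fresh carrier, and salt in the second phase turns spent carrier back into fresh.

substrate 24 mM; salt in the second phase 60.0 mM; spent carrier 1.2 mM; impurity 0.23 mM; time 1.5 min; volume of the second phase over the first 0.50

    spent carrier + salt in the second phase ⇌ fresh carrier + spent salt in the second phase (K1 = 1.0, k1 = 20 M⁻¹ s⁻¹)
    substrate + fresh carrier → target + spent carrier (k2 = 24 M⁻¹ s⁻¹)
    crystals ⇌ target, rate k3*(cs3 - [target]) while solid is left; crystals form when [target] > cs3 (cs3 = 20 mM, k3 = 0.43 s⁻¹)
    fresh carrier + impurity → spent catalyst (k4 = 66000 M⁻¹ s⁻¹)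
    2 substrate → self-condensation product (k5 = 0.0012 M⁻¹ s⁻¹)

- in percentages every species weighs as the substrate in it: one self-condensation product counts as two
- for target the crystals are counted in
- two of one species on the left: rate k times its square, two consumed each time
- in the second phase: salt in the second phase, spent salt in the second phase; everything else is in the first
- charges count per volume of the first phase; a concentration in a rate is the amount of a species over the volume of its own phase; every rate counts per litre of the first phase
- as a solid, counted per litre of solution: crystals
- run time (flask): 1.5 min

1. the target and crystals together standing at 1.5 min, as a percentage of the substrate charged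
2. concentration of target in solution at 1.5 min, in percent of saturation

I follow one carrier molecule. Once fresh, it meets a fork: at the charges, impurity takes it at 15.2 s⁻¹ and substrate at 0.576 s⁻¹, so nearly all of the first fresh carrier goes to impurity. That leaves 0.970 mM of working carrier. I then tabulate, per molecule, the rates out of spent form, back from fresh form through spent salt, and on through substrate:

- Substrate as charged: out 2.40 s⁻¹, back none, on 0.576 s⁻¹, fresh share 80.6%.
- Half the substrate converted: out 1.92 s⁻¹, back 0.480 s⁻¹, on 0.288 s⁻¹, fresh share 71.4%.

Fresh share is out over the sum of the three. Reading down, the out column falls and the back column opens, so the share sinks. Reading across the second row, a molecule leaves spent form faster than it returns, so fresh carrier is the resting state of the round.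

I take the second row as the mean of the run. The working constant, a pseudo-first-order constant for substrate, is k2 times fresh share times working carrier: 0.998 min⁻¹. Over 1.5 min it gives an estimate of 77.6% converted, which is 93.1% of saturation, so I expect no crystals.

The forecast gives 76.7% (74% to 79%) and 92% (89% to 95%), reasoning that “the shuttle then slows as the second-phase salt shifts toward its spent form”. My figure stands 0.90 percentage points above it.

The flask gives 76.8% at 92.1% of saturation. At 1.50 min, fresh carrier is made at 0.991 of the rate at which it is used up, each step taken net. At 0.750 min, the working constant gives 52.7% converted, and the flask holds 53.5% as target and crystals.

For the same flask left until 2.5 min, the working constant gives 91.8%. The computed result is 90.2%, with crystals at 6.54%.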